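The numbering is C1 = alkene carbon bearing the isopropyl group, C2 = its alkene partner, C3/C4 = epoxide, C7=C8 with C19H2OH on C8, C9 = ketone, C12 = CHCH3, C13 = CHOH, C14 = ketone.
The key step is possible because O13 and the C9 carbonyl are 1,5-related and the C12 methyl is next to C13. C9–C10–C11–C12–C13 plus O13 therefore fold into a 2,3-cis-substituted pyran ring: its ring oxygen is the later hydroxyl, its acetal carbon is the later ketone, and it is the [4+2] adduct of a glyoxylate (C13, C14) and a 1-silyloxypenta-1,3-diene (C9–C12 and the methyl).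
The retrosynthesis cuts C1=C2 (ring-closing Horner–Wadsworth–Emmons), C8–C9 (vinyllithium on a δ-lactone), C14–C1 (phosphonate acylation), C12–C13 together with O13–C9 (hetero-Diels–Alder) and C7=C8 (iodo-ylide Wittig).
In the forward direction the pyran ring comes first, followed by saturation, ketophosphonate and lactone, while nerol is converted in parallel into the epoxy vinyl iodide. Union at C8–C9 opens the pyran, the 14-membered ring closes last at C1=C2, and desilylation ends the route.
C12 and C13 come from the endo, ligand-controlled cycloaddition and C3 and C4 from Sharpless epoxidation of the Z allylic alcohol. The 7Z alkene comes from the stabilised iodo ylide and retentive lithiation, and the 1E alkene from the phosphonate olefination.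

Key step: step 2

Remark on the chemistry: the target is taken to exist as the open C13-hydroxy C9-ketone that is drawn, not as its transannular hemiketal.

Step 1
Reactants: 1 (E)-pent-2-enal
Product: 2 (1E,3E)-1-(tert-butyldimethylsilyloxy)penta-1,3-diene
Conditions: TBSOTf, Et3N, Et2O, 0 °C to rt; distillation
Reagents that add atoms: tert-butyldimethylsilyl trifluoromethanesulfonate, CC(C)(C)[Si](C)(C)OS(=O)(=O)C(F)(F)F
Why: Soft enolisation to a silyl dienol ether (O-silylation of the enal, then γ-deprotonation by the amine) should give mainly the 1E,3E isomer, because the s-trans enal fixes the enol ether as E and allylic strain in the deprotonation favours the E propenyl unit.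

Step 2
Reactants: 2 (1E,3E)-1-(tert-butyldimethylsilyloxy)penta-1,3-diene; 3 ethyl glyoxylate
Product: 4 ethyl (2S,3R,6S)-6-(tert-butyldimethylsilyloxy)-3-methyl-3,6-dihydro-2H-pyran-2-carboxylate (all-cis; pyran C2 = C13, C3 = C12, C6 = C9)
Conditions: Cu(OTf)2 (10 mol %), 2,2'-(propane-2,2-diyl)bis[(4S)-4-tert-butyl-4,5-dihydrooxazole] (11 mol %), CH2Cl2, −78 to −40 °C; 2 (1.5 equiv), freshly distilled 3; Et3N quench
Reagents that add atoms: none
Why: The square-planar bis(oxazoline) complex of divalent copper chelates 3 through the aldehyde and ester oxygens and lowers its LUMO, so the methyl-bearing diene terminus, which holds the largest HOMO coefficient of a 1-oxygenated diene, bonds to the aldehyde carbon (C12–C13) while the aldehyde oxygen bonds to the silyloxy-bearing terminus (O13–C9), either in one asynchronous event or as a vinylogous Mukaiyama addition followed by collapse of the copper alkoxide on the silyloxocarbenium ion. The closest known reaction type is the catalytic enantioselective hetero-Diels–Alder reaction of glyoxylate esters with 1-alkoxy- and 1-silyloxydienes under chiral Lewis acid catalysis. The only ring formed is the six-membered dihydropyran, closed in the [4+2] mode (a 6-exo-trig O-attack on the oxocarbenium carbon in the stepwise limit). Suprafacial addition to the E,E-diene places the C12 methyl and the C9 silyloxy group cis, the ester-endo transition state places the C13 ester cis to both (2,3-cis, that is C12/C13 syn), and the tert-butyl groups of the (S,S)-ligand block the re face of the chelated aldehyde so that si-face attack gives 13S and with it 12R, the C9 acetal centre being temporary. The step needs regio-, endo- and facial selectivity plus discrimination among diene isomers: the 1-silyloxy donor fixes the regiochemistry, two-point binding of the glyoxylate fixes the endo and facial bias, and only the E,E isomer of 2 reaches the s-cis conformation, so Z isomers stay behind.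

Step 3
Reactants: 4 ethyl (2S,3R,6S)-6-(tert-butyldimethylsilyloxy)-3-methyl-3,6-dihydro-2H-pyran-2-carboxylate
Product: 5 ethyl (2S,3R,6S)-6-(tert-butyldimethylsilyloxy)-3-methyloxane-2-carboxylate
Conditions: H2 (1 atm), 10% Pd/C, EtOAc, rt
Reagents that add atoms: none
Why: Heterogeneous catalytic hydrogenation under neutral conditions saturates the only C=C bond (C10=C11) and leaves the silyl acetal, the ester and the three stereocentres untouched.

Step 4
Reactants: 6 1-bromo-2-methylpropane
Product: 7 diethyl (2-methylpropyl)phosphonate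
Conditions: P(OEt)3, neat, 150–160 °C, volatile halide distilled off
Reagents that add atoms: triethyl phosphite, CCOP(OCC)OCC
Why: Michaelis–Arbuzov reaction, in which phosphorus displaces the primary bromide and the bromide then dealkylates the phosphonium ion, driven forward by distilling off the volatile ethyl halide.

Step 5
Reactants: 5 ethyl (2S,3R,6S)-6-(tert-butyldimethylsilyloxy)-3-methyloxane-2-carboxylate; 7 diethyl (2-methylpropyl)phosphonate
Product: 9 diethyl {1-[(2S,3R,6S)-6-(tert-butyldimethylsilyloxy)-3-methyloxan-2-yl]-3-methyl-1-oxobutan-2-yl}phosphonate (both epimers at C1), via lithiated phosphonate 8 (not isolated)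
Conditions: 7 (2.2 equiv), n-BuLi (2.1 equiv), THF, −78 °C; then 5, −78 to −30 °C; aq NH4Cl
Reagents that add atoms: none
Why: Acylation of a lithiated alkylphosphonate by an ester (Corey–Kwiatkowski ketophosphonate synthesis) forms C14–C1, and the product is at once deprotonated at C1 by the second equivalent of 8, which stops further addition and shields C13 from epimerisation, while the new C1 centre is of no consequence because it becomes sp2 in step 17.

Step 6
Reactants: 9 diethyl {1-[(2S,3R,6S)-6-(tert-butyldimethylsilyloxy)-3-methyloxan-2-yl]-3-methyl-1-oxobutan-2-yl}phosphonate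
Product: 10 diethyl {1-[(2S,3R)-6-hydroxy-3-methyloxan-2-yl]-3-methyl-1-oxobutan-2-yl}phosphonate (lactol, both anomers)
Conditions: HF·pyridine, pyridine, THF, 0 °C
Reagents that add atoms: none
Why: Fluoride cleavage of the anomeric silyl ether in a buffered, slightly acidic medium frees the lactol without generating the phosphonate anion, so no olefination with the open-chain C9 aldehyde tautomer can start.

Step 7
Reactants: 10 diethyl {1-[(2S,3R)-6-hydroxy-3-methyloxan-2-yl]-3-methyl-1-oxobutan-2-yl}phosphonate
Product: 11 diethyl {3-methyl-1-[(2S,3R)-3-methyl-6-oxooxan-2-yl]-1-oxobutan-2-yl}phosphonate (δ-lactone)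
Conditions: TEMPO (cat), PhI(OAc)2, CH2Cl2, rt
Reagents that add atoms: none
Why: Oxoammonium-mediated (TEMPO) oxidation of a lactol to the δ-lactone raises C9 to the acyl level under near-neutral conditions that do not enolise C13.

Step 8
Reactants: 12 nerol
Product: 13 [(2S,3R)-3-methyl-3-(4-methylpent-3-en-1-yl)oxiran-2-yl]methanol
Conditions: Ti(OiPr)4 (5 mol %), L-(+)-diethyl tartrate (6 mol %), t-BuOOH, 4 Å MS, CH2Cl2, −20 °C
Reagents that add atoms: tert-butyl hydroperoxide, CC(C)(C)OO
Why: Sharpless asymmetric epoxidation, in which the allylic hydroxyl binds the titanium tartrate peroxide complex so that only the C3=C4 alkene reacts, L-(+)-tartrate selects the face that gives the 2S,3R epoxy alcohol (C3 S and C4 R of the target), and the Z geometry of nerol becomes the cis relation of C2 and C5 on the oxirane.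

Step 9
Reactants: 13 [(2S,3R)-3-methyl-3-(4-methylpent-3-en-1-yl)oxiran-2-yl]methanol
Product: 14 (2S,3R)-2-{[(4-methoxybenzyl)oxy]methyl}-3-methyl-3-(4-methylpent-3-en-1-yl)oxirane
Conditions: NaH, PMBCl, Bu4NI (cat), THF/DMF, 0 °C to rt
Reagents that add atoms: 4-methoxybenzyl chloride, COc1ccc(CCl)cc1
Why: Williamson etherification of the primary alkoxide, which in an aprotic medium outruns Payne rearrangement and installs a group that is later removed oxidatively in the presence of silyl ethers.

Step 10
Reactants: 14 (2S,3R)-2-{[(4-methoxybenzyl)oxy]methyl}-3-methyl-3-(4-methylpent-3-en-1-yl)oxirane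
Product: 16 3-[(2R,3S)-3-{[(4-methoxybenzyl)oxy]methyl}-2-methyloxiran-2-yl]propanal, via secondary ozonide 15 (not isolated)
Conditions: O3, CH2Cl2, −78 °C, stopped at consumption of 14; then PPh3, −78 °C to rt
Reagents that add atoms: ozone, [O-][O+]=O
Why: Ozonolysis with reductive work-up cleaves the only remaining alkene, which is far more reactive towards ozone than the anisyl ring, and exposes C7 as the aldehyde.

Step 11
Reactants: 16 3-[(2R,3S)-3-{[(4-methoxybenzyl)oxy]methyl}-2-methyloxiran-2-yl]propanal
Product: 17 ethyl (2Z)-2-iodo-5-[(2R,3S)-3-{[(4-methoxybenzyl)oxy]methyl}-2-methyloxiran-2-yl]pent-2-enoate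
Conditions: Ph3P=CHCO2Et, NIS, CH2Cl2, −20 °C; then 16, −20 °C to rt
Reagents that add atoms: ethyl (triphenylphosphoranylidene)acetate, CCOC(=O)C=P(c1ccccc1)(c1ccccc1)c1ccccc1; N-iodosuccinimide, O=C1CCC(=O)N1I
Why: Wittig olefination with a stabilised α-iodo ylide, formed in the flask by iodination of the parent ylide, places the ester trans to the chain as stabilised ylides do, so that iodine is cis to C6 and the Z iodoalkene already has the C7=C8 geometry of the target.

Step 12
Reactants: 17 ethyl (2Z)-2-iodo-5-[(2R,3S)-3-{[(4-methoxybenzyl)oxy]methyl}-2-methyloxiran-2-yl]pent-2-enoate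
Product: 18 (2Z)-2-iodo-5-[(2R,3S)-3-{[(4-methoxybenzyl)oxy]methyl}-2-methyloxiran-2-yl]pent-2-en-1-ol
Conditions: i-Bu2AlH (2.3 equiv), CH2Cl2, −78 °C; aq potassium sodium tartrate
Reagents that add atoms: none
Why: Low-temperature 1,2-reduction of the conjugated ester by two hydride equivalents gives the allylic alcohol (C19) under conditions to which trisubstituted epoxides, vinyl iodides and PMB ethers are inert.

Step 13
Reactants: 11 diethyl {3-methyl-1-[(2S,3R)-3-methyl-6-oxooxan-2-yl]-1-oxobutan-2-yl}phosphonate; 18 (2Z)-2-iodo-5-[(2R,3S)-3-{[(4-methoxybenzyl)oxy]methyl}-2-methyloxiran-2-yl]pent-2-en-1-ol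
Product: 21 open-chain (3S,4R,7Z,12R,13S) seco diol: C2-OPMB 3,4-epoxide 8-(hydroxymethyl)-7-en-9-one 12-methyl-13-hydroxy-14-ketone carrying the C1 isopropyl diethylphosphonate, via sodium phosphonoenolate 19 (not isolated), via vinyllithium alkoxide 20 (not isolated)
Conditions: 11, NaH (1.0 equiv), THF, 0 °C then −78 °C; separately 18 (1.2 equiv), t-BuLi (3.7 equiv), Et2O, −78 °C; combine at −78 °C; aq NH4Cl
Reagents that add atoms: none
Why: Addition of a vinyllithium to a δ-lactone, stopped at the tetrahedral lithium hemiketal until the quench, forms C8–C9 and releases the ring oxygen as the C13 hydroxyl: iodine–lithium exchange at −78 °C retains the alkene geometry and is much faster than attack on the hindered trisubstituted epoxide, the neighbouring alkoxide rules out β-elimination and silyl migration, and prior conversion of the ketophosphonate into enolate 19 removes its acidic proton and masks C14, leaving the lactone carbonyl as the only electrophile.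

Step 14
Reactants: 21 open-chain seco diol
Product: 22 13,19-bis(triethylsilyl) ether of 21
Conditions: TESCl, imidazole, DMF, 0 °C to rt
Reagents that add atoms: chlorotriethylsilane, CC[Si](Cl)(CC)CC
Why: Silyl ether formation on the primary allylic and the secondary C13 hydroxyl of the open hydroxy enone tautomer, which drains any hemiketal because its tertiary hydroxyl is silylated far more slowly, and the non-Lewis-acidic chloride and imidazole spare the epoxide and the Z enone.

Step 15
Reactants: 22 13,19-bis(triethylsilyl) ether of 21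
Product: 23 C2 primary epoxy alcohol (PMB removed, otherwise as 22)
Conditions: DDQ, CH2Cl2/pH 7 phosphate buffer, 0 °C
Reagents that add atoms: none
Why: Oxidative cleavage of the PMB ether by DDQ (hydride abstraction from the electron-rich benzylic position, then hydrolysis) in a buffered two-phase medium is orthogonal to the TES ethers, the epoxide, the enone and the ketophosphonate.

Step 16
Reactants: 23 C2 primary epoxy alcohol
Product: 24 C2 epoxy aldehyde (spatial arrangement of the epoxide unchanged; the C3 descriptor reads R only through the priority rules)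
Conditions: Dess–Martin periodinane, pyridine, CH2Cl2, 0 °C to rt
Reagents that add atoms: none
Why: Dess–Martin oxidation of the primary epoxy alcohol under pyridine buffering gives the epoxy aldehyde without epimerisation or epoxide opening and is routinely used next to β-ketophosphonates.

Step 17
Reactants: 24 C2 epoxy aldehyde
Product: 25 (1E,3S,4R,7Z,12R,13S) 14-membered macrocycle, 13,19-bis(triethylsilyl) ether of the target
Conditions: K2CO3, 18-crown-6, toluene, slow addition to about 1 mM, rt to 50 °C
Reagents that add atoms: none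
Why: Intramolecular Horner–Wadsworth–Emmons olefination under mild heterogeneous base and high dilution closes the 14-membered ring at C1=C2, the aldehyde being far more reactive than the hindered C9 enone carbonyl, and reversible addition followed by syn elimination should favour the E enone in which the C14 acyl group and C3 are trans and the ring spans the alkene in a transoid way.

Step 18
Reactants: 25 13,19-bis(triethylsilyl) ether of the target
Product: 26 CNP0251075.1, the (1E,3S,4R,7Z,12R,13S) epoxy diketo diol
Conditions: HF·pyridine, pyridine, THF, 0 °C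
Reagents that add atoms: none
Why: Fluoride-mediated cleavage of both TES ethers in pyridine-buffered HF is mild enough for the epoxide, the two enones and the α-hydroxy ketone, so that no stereocentre or alkene geometry is disturbed.

Compound list
1 | (E)-pent-2-enal | CC/C=C/C=O | starting material
2 | (1E,3E)-1-(tert-butyldimethylsilyloxy)penta-1,3-diene | C/C=C/C=C/O[Si](C)(C)C(C)(C)C | intermediate
3 | ethyl glyoxylate | CCOC(=O)C=O | starting material
4 | ethyl (2S,3R,6S)-6-(tert-butyldimethylsilyloxy)-3-methyl-3,6-dihydro-2H-pyran-2-carboxylate | CCOC(=O)[C@H]1O[C@@H](O[Si](C)(C)C(C)(C)C)C=C[C@H]1C | intermediate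
5 | ethyl (2S,3R,6S)-6-(tert-butyldimethylsilyloxy)-3-methyloxane-2-carboxylate | CCOC(=O)[C@H]1O[C@@H](O[Si](C)(C)C(C)(C)C)CC[C@H]1C | intermediate
6 | 1-bromo-2-methylpropane | CC(C)CBr | starting material
7 | diethyl (2-methylpropyl)phosphonate | CCOP(=O)(CC(C)C)OCC | intermediate
8 | diethyl (1-lithio-2-methylpropyl)phosphonate | [Li]C(C(C)C)P(=O)(OCC)OCC | intermediate
9 | ketophosphonate silyl acetal | CCOP(=O)(OCC)C(C(C)C)C(=O)[C@H]1O[C@@H](O[Si](C)(C)C(C)(C)C)CC[C@H]1C | intermediate
10 | ketophosphonate lactol | CCOP(=O)(OCC)C(C(C)C)C(=O)[C@H]1OC(O)CC[C@H]1C | intermediate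
11 | ketophosphonate δ-lactone | CCOP(=O)(OCC)C(C(C)C)C(=O)[C@H]1OC(=O)CC[C@H]1C | intermediate
12 | nerol | OC/C=C(/C)CCC=C(C)C | starting material
13 | (2S,3R)-2,3-epoxynerol | OC[C@@H]1O[C@]1(C)CCC=C(C)C | intermediate
14 | PMB ether of 13 | COc1ccc(COC[C@@H]2O[C@]2(C)CCC=C(C)C)cc1 | intermediate
15 | secondary ozonide of 14 | COc1ccc(COC[C@@H]2O[C@]2(C)CCC3OOC(C)(C)O3)cc1 | intermediate
16 | epoxy aldehyde (C7 aldehyde) | COc1ccc(COC[C@@H]2O[C@]2(C)CCC=O)cc1 | intermediate
17 | (Z)-α-iodo enoate | COc1ccc(COC[C@@H]2O[C@]2(C)CC/C=C(\I)C(=O)OCC)cc1 | intermediate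
18 | (Z)-2-iodo allylic alcohol | COc1ccc(COC[C@@H]2O[C@]2(C)CC/C=C(\I)CO)cc1 | intermediate
19 | sodium phosphonoenolate of 11 | CCOP(=O)(OCC)C(C(C)C)=C([O-])[C@H]1OC(=O)CC[C@H]1C.[Na+] | intermediate
20 | vinyllithium lithium alkoxide from 18 | COc1ccc(COC[C@@H]2O[C@]2(C)CC/C=C(\[Li])CO[Li])cc1 | intermediate
21 | open-chain seco diol | COc1ccc(COC[C@@H]2O[C@]2(C)CC/C=C(/CO)C(=O)CC[C@@H](C)[C@H](O)C(=O)C(C(C)C)P(=O)(OCC)OCC)cc1 | intermediate
22 | 13,19-bis-TES ether of 21 | COc1ccc(COC[C@@H]2O[C@]2(C)CC/C=C(/CO[Si](CC)(CC)CC)C(=O)CC[C@@H](C)[C@H](O[Si](CC)(CC)CC)C(=O)C(C(C)C)P(=O)(OCC)OCC)cc1 | intermediate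
23 | C2 epoxy alcohol | OC[C@@H]1O[C@]1(C)CC/C=C(/CO[Si](CC)(CC)CC)C(=O)CC[C@@H](C)[C@H](O[Si](CC)(CC)CC)C(=O)C(C(C)C)P(=O)(OCC)OCC | intermediate
24 | C2 epoxy aldehyde | O=C[C@@H]1O[C@]1(C)CC/C=C(/CO[Si](CC)(CC)CC)C(=O)CC[C@@H](C)[C@H](O[Si](CC)(CC)CC)C(=O)C(C(C)C)P(=O)(OCC)OCC | intermediate
25 | macrocyclic bis-TES ether | CC(C)/C1=C\[C@@H]2O[C@]2(C)CC/C=C(/CO[Si](CC)(CC)CC)C(=O)CC[C@@H](C)[C@H](O[Si](CC)(CC)CC)C1=O | intermediate
26 | CNP0251075.1 | CC(C)/C1=C\[C@@H]2O[C@]2(C)CC/C=C(/CO)C(=O)CC[C@@H](C)[C@H](O)C1=O | target

Total step count: 18. Longest linear sequence: 12 steps (1, 2, 3, 5, 6, 7, 13, 14, 15, 16, 17, 18).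

Steps most likely to fail

**Step 17 (ring closure).**
- Risk: the fully substituted, isopropyl-flanked phosphonate carbanion may add to the aldehyde too slowly. Oligomerisation, base-induced unravelling of the epoxy aldehyde, vinylogous elimination at C19 or loss of control over the C1=C2 geometry could then compete with cyclisation.
- Fallback, from 5 and 18 back to 25: the C1=C2 bond is made in the open chain, where concentration can be high and geometric isomers can be separated. The ring is then closed at C8–C9 by a Nozaki–Hiyama–Kishi reaction.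
- Western half: acetal 5 is opened with propane-1,3-dithiol and BF3·OEt2 to the hydroxy dithiane ester F1. This is silylated (TESCl, imidazole) to the TES ether F2 and acylated with 8 as in step 5 to the dithiane ketophosphonate F3.
- Eastern half: iodo alcohol 18 is silylated to the iodo TES ether F4, freed from PMB with DDQ to the iodo epoxy alcohol F5 and oxidised with Dess–Martin periodinane to the iodo epoxy aldehyde F6.
- Union and closure: intermolecular olefination of F3 with F6 (LiCl, DBU, MeCN) gives the open-chain 1E enone F7. MeI and CaCO3 in aqueous MeCN unmask the C9 aldehyde F8. CrCl2 with catalytic NiCl2 in DMSO at high dilution closes the ring to the macrocyclic C9 carbinol F9 (both epimers), and Dess–Martin oxidation gives 25.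

**Step 13 (fragment union).**
- Risk: the vinyllithium may cyclise on to its own epoxide, take a proton from the lactone α-methylene group, or add a second time after premature collapse of the hemiketal alkoxide.
- Fallback, from 11 and 18 back to 22: the lactone is opened first and a softer vinylmagnesium reagent meets an N-methoxy-N-methylamide, whose chelated adduct cannot add twice.
- Lactone 11 reacts with MeNH(OMe)·HCl and AlMe3 to give the hydroxy amide F10. TESCl and imidazole give the amide TES ether F11, and NaH converts it into the sodium enolate F12.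
- Iodo alcohol 18 is treated with i-PrMgCl·LiCl (2.1 equiv, THF, −30 °C) to give the vinylmagnesium magnesium alkoxide F13.
- Combination of F12 and F13 gives the C19-hydroxy enone F14, and TESCl with imidazole gives 22.

**Step 2 (cycloaddition).**
- Risk: the reaction may drift into the open-chain vinylogous Mukaiyama aldol manifold. The endo preference or the facial selectivity may be weak, or the Lewis acid may ionise the allylic silyl acetal.
- Fallback, from 3 back to 10: the same C12–C13 bond is made by reagent-controlled crotylboration, and the same pyran is closed afterwards by hydroformylation.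
- Aldehyde 3 reacts at −78 °C with (Z)-crotyldiisopinocampheylborane derived from (+)-α-pinene (si-face attack, closed chair transition state, ethanolamine work-up) to give the syn homoallylic alcohol F15.
- Rh(acac)(CO)2 with BIPHEPHOS under CO/H2 adds C9 at the alkene terminus, and the aldehyde closes to the lactol ester F16.
- TBSCl and imidazole give the silyl acetal F17 (both anomers, one of them being 5). Acylation with 8 as in step 5 gives the ketophosphonate silyl acetal F18 (both anomers), and HF·pyridine as in step 6 gives 10.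

Further compounds
F1 | step 17 | ethyl (2S,3R)-5-(1,3-dithian-2-yl)-2-hydroxy-3-methylpentanoate | CCOC(=O)[C@@H](O)[C@H](C)CCC1SCCCS1
F2 | step 17 | ethyl (2S,3R)-5-(1,3-dithian-2-yl)-3-methyl-2-(triethylsilyloxy)pentanoate | CCOC(=O)[C@@H](O[Si](CC)(CC)CC)[C@H](C)CCC1SCCCS1
F3 | step 17 | dithiane ketophosphonate (C9 dithiane, 13-OTES, C14 ketone, C1 isopropyl phosphonate) | CCOP(=O)(OCC)C(C(C)C)C(=O)[C@@H](O[Si](CC)(CC)CC)[C@H](C)CCC1SCCCS1
F4 | step 17 | TES ether of 18 | COc1ccc(COC[C@@H]2O[C@]2(C)CC/C=C(\I)CO[Si](CC)(CC)CC)cc1
F5 | step 17 | iodo epoxy alcohol (C2-OH, 19-OTES) | OC[C@@H]1O[C@]1(C)CC/C=C(\I)CO[Si](CC)(CC)CC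
F6 | step 17 | iodo epoxy aldehyde (C2 aldehyde, 19-OTES) | O=C[C@@H]1O[C@]1(C)CC/C=C(\I)CO[Si](CC)(CC)CC
F7 | step 17 | open-chain 1E enone with C8 iodide and C9 dithiane | CC(C)/C(=C\[C@@H]1O[C@]1(C)CC/C=C(\I)CO[Si](CC)(CC)CC)C(=O)[C@@H](O[Si](CC)(CC)CC)[C@H](C)CCC2SCCCS2
F8 | step 17 | open-chain 1E enone with C8 iodide and C9 aldehyde | CC(C)/C(=C\[C@@H]1O[C@]1(C)CC/C=C(\I)CO[Si](CC)(CC)CC)C(=O)[C@@H](O[Si](CC)(CC)CC)[C@H](C)CCC=O
F9 | step 17 | macrocyclic C9 carbinol, 13,19-bis-TES (both C9 epimers) | CC(C)/C1=C\[C@@H]2O[C@]2(C)CC/C=C(/CO[Si](CC)(CC)CC)C(O)CC[C@@H](C)[C@H](O[Si](CC)(CC)CC)C1=O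
F10 | step 13 | C13-hydroxy C9 N-methoxy-N-methylamide ketophosphonate | CON(C)C(=O)CC[C@@H](C)[C@H](O)C(=O)C(C(C)C)P(=O)(OCC)OCC
F11 | step 13 | 13-OTES ether of F10 | CON(C)C(=O)CC[C@@H](C)[C@H](O[Si](CC)(CC)CC)C(=O)C(C(C)C)P(=O)(OCC)OCC
F12 | step 13 | sodium enolate of F11 | CON(C)C(=O)CC[C@@H](C)[C@H](O[Si](CC)(CC)CC)C([O-])=C(C(C)C)P(=O)(OCC)OCC.[Na+]
F13 | step 13 | vinylmagnesium chloride magnesium alkoxide from 18 | COc1ccc(COC[C@@H]2O[C@]2(C)CC/C=C(\[Mg]Cl)CO[Mg]Cl)cc1
F14 | step 13 | seco enone with free C19 hydroxyl and 13-OTES | COc1ccc(COC[C@@H]2O[C@]2(C)CC/C=C(/CO)C(=O)CC[C@@H](C)[C@H](O[Si](CC)(CC)CC)C(=O)C(C(C)C)P(=O)(OCC)OCC)cc1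
F15 | step 2 | ethyl (2S,3R)-2-hydroxy-3-methylpent-4-enoate | C=C[C@@H](C)[C@H](O)C(=O)OCC
F16 | step 2 | ethyl (2S,3R)-6-hydroxy-3-methyloxane-2-carboxylate (both anomers) | CCOC(=O)[C@H]1OC(O)CC[C@H]1C
F17 | step 2 | ethyl (2S,3R)-6-(tert-butyldimethylsilyloxy)-3-methyloxane-2-carboxylate (both anomers) | CCOC(=O)[C@H]1OC(O[Si](C)(C)C(C)(C)C)CC[C@H]1C
F18 | step 2 | ketophosphonate silyl acetal (both anomers) | CCOP(=O)(OCC)C(C(C)C)C(=O)[C@H]1OC(O[Si](C)(C)C(C)(C)C)CC[C@H]1C
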